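**Retrosynthetic overview**

1. Numbering: chain C1 (ArOCH2) to C8 (γ-lactone C=O). The route rests on C1–C5, with the C3 methyl and the oxygens on C2, C3 and C5, being a masked 4-methyl-5,6-dihydro-2H-pyran-2-one (ring C2=O is C1, C3 is C2, C4–CH3 is C3, C5 is C4, C6–O1 is C5–O), the half-hydrogenated form of 4,6-dimethyl-2-pyrone.
2. Disconnections, latest first: ArO–C1 (Mitsunobu with umbelliferone); C7–CH3 (γ-lactone enolate, trans to C5); C1 ester to CH2OH; C2/C3 diol back to a C2–C3 oxirane opened at C3 with inversion; oxirane back to the C2=C3 bond of the δ-lactone (peroxide conjugate addition anti to the C5 side chain); C5–H back to the pyrone (asymmetric hydrogenation); C6–C7 back to 4,6-dimethyl-2-pyrone plus tert-butyl bromoacetate.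
3. Ring order: pyrone (bought) → chiral δ-lactone → fused oxirane → γ-lactone C5–O–C8 (the δ-lactone is given up on hydrolysis) → temporary dioxolane on C2/C3 → coumarin attached last.

Key step: step 3

The enantiomer of the MeO-BIPHEP ligand is chosen to deliver the (S)-lactone 5; the sense of induction belongs to the catalyst, and one calibration run settles the choice.

**Route**

Step 1
Reactants: 1 4,6-dimethyl-2H-pyran-2-one; 2 tert-butyl bromoacetate
Product: 4 tert-butyl 3-(4-methyl-2-oxo-2H-pyran-6-yl)propanoate, via lithium trienolate of the pyrone 3 (not isolated)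
Conditions: LDA (1.05 equiv), THF, −78 °C; then 2, −78 → −40 °C
Reagents that add atoms: none
Why: Lateral (vinylogous) deprotonation of the 6-methyl group gives the linearly conjugated trienolate 3, which is alkylated at its exocyclic carbon by the α-bromo ester in an SN2 reaction that restores the pyrone, whereas the 4-methyl group would give only a cross-conjugated anion.

Step 2
Reactants: 4 tert-butyl 3-(4-methyl-2-oxo-2H-pyran-6-yl)propanoate
Product: 5 tert-butyl 3-[(2S)-4-methyl-6-oxo-3,6-dihydro-2H-pyran-2-yl]propanoate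
Conditions: [Ru(OAc)2(MeO-BIPHEP)] (1 mol%, in the antipode that leads to the (S)-lactone), HBF4·OEt2 (2 mol%), H2 (60 bar), CH2Cl2, 60 °C; stopped after one equivalent of H2
Reagents that add atoms: none
Why: Ruthenium–biaryl-diphosphine catalysed asymmetric hydrogenation of 2-pyrones saturates the 5,6-enol-ester double bond and leaves the conjugated, trisubstituted 3,4-double bond, with the chiral ligand setting C5 as S.

Step 3
Reactants: 5 tert-butyl 3-[(2S)-4-methyl-6-oxo-3,6-dihydro-2H-pyran-2-yl]propanoate
Product: 7 tert-butyl 3-[(1S,4S,6S)-6-methyl-2-oxo-3,7-dioxabicyclo[4.1.0]heptan-4-yl]propanoate, via potassium β-peroxy enolate 6 (not isolated)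
Conditions: t-BuOOH (5.5 M in decane, 1.5 equiv), KOt-Bu (0.2 equiv), THF, −20 → 0 °C
Reagents that add atoms: tert-butyl hydroperoxide, CC(C)(C)OO
Why: Weitz–Scheffer nucleophilic epoxidation: the tert-butylperoxide anion adds in conjugate fashion to the methyl-bearing β-carbon C3 of the unsaturated δ-lactone to give enolate 6, whose α-carbon C2 then displaces tert-butoxide from the O–O bond. The oxirane is closed 3-exo-tet by the enolate carbon on the proximal peroxide oxygen. C3 is set by axial attack on the half-chair lactone from the face opposite the pseudo-equatorial C5 side chain, and C2 follows necessarily because a three-membered ring can only be cis-fused to the six-membered ring. The closest known reaction is the alkaline peroxide epoxidation of 6-substituted 5,6-dihydropyran-2-ones, which gives the epoxide trans to the 6-substituent. The step needs facial selectivity only (the regiochemistry is fixed by the polarity of the enoate), and the single C5 stereocentre of the ring secures it; catalytic base and anhydrous peroxide keep the lactone closed so that the template is not lost. The tert-butyl ester is inert to the peroxide anion.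

Step 4
Reactants: 7 tert-butyl 3-[(1S,4S,6S)-6-methyl-2-oxo-3,7-dioxabicyclo[4.1.0]heptan-4-yl]propanoate
Product: 10 (2S,3R)-2,3-dihydroxy-3-methyl-4-[(2S)-5-oxooxolan-2-yl]butanoic acid, via dihydroxy δ-lactone tert-butyl ester 8 (not isolated), via dihydroxy δ-lactone acid 9 (not isolated)
Conditions: TFA/H2O/THF (1:1:2), 0 °C → rt; then evaporate, TFA/H2O (95:5), rt; evaporate from toluene
Reagents that add atoms: water, O
Why: Acid-catalysed hydrolysis of a glycidic lactone in which water attacks the protonated oxirane at the tertiary β-carbon C3 anti to the leaving oxygen (inversion at C3, retention at C2, the α-carbon being deactivated and a free C3 cation disfavoured by the carbonyl) to give 8, followed by acidolysis of the tert-butyl ester to 9 and acyl-transfer lactone exchange to the more stable five-membered lactone 10, none of which breaks the C2–O or C5–O bonds.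

Step 5
Reactants: 10 (2S,3R)-2,3-dihydroxy-3-methyl-4-[(2S)-5-oxooxolan-2-yl]butanoic acid
Product: 11 methyl (4S,5R)-2,2,5-trimethyl-5-{[(2S)-5-oxooxolan-2-yl]methyl}-1,3-dioxolane-4-carboxylate
Conditions: 2,2-dimethoxypropane, MeOH, TsOH·H2O (cat.), 40 °C; Et3N, concentrate
Reagents that add atoms: methanol, CO; 2,2-dimethoxypropane, COC(C)(C)OC
Why: Fischer esterification and isopropylidene ketal formation under the conditions used for tartaric acid are unambiguous because C2/C3 is the only diol present, and any material still in the δ-lactone form 9 should be drawn into 11 since only the open C1 ester can carry the dioxolane with C1 and C4 trans while the C5 hydroxyl relactonises onto C8.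

Step 6
Reactants: 11 methyl (4S,5R)-2,2,5-trimethyl-5-{[(2S)-5-oxooxolan-2-yl]methyl}-1,3-dioxolane-4-carboxylate
Product: 12 (5S)-5-{[(4R,5R)-5-(hydroxymethyl)-2,2,4-trimethyl-1,3-dioxolan-4-yl]methyl}oxolan-2-one
Conditions: NaBH4 (2 equiv), EtOH, 0 °C; aq. NH4Cl
Reagents that add atoms: none
Why: Chemoselective borohydride reduction, in which the methyl ester activated by the adjacent dioxolane oxygen should be reduced well before the unactivated γ-lactone at 0 °C, with no stereocentre touched.

Step 7
Reactants: 12 (5S)-5-{[(4R,5R)-5-(hydroxymethyl)-2,2,4-trimethyl-1,3-dioxolan-4-yl]methyl}oxolan-2-one; 13 iodomethane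
Product: 15 (3R,5S)-5-{[(4R,5R)-5-(hydroxymethyl)-2,2,4-trimethyl-1,3-dioxolan-4-yl]methyl}-3-methyloxolan-2-one, via dilithio alkoxide enolate 14 (not isolated)
Conditions: LDA (2.2 equiv), THF, −78 °C; MeI (1.3 equiv), −78 → −50 °C; AcOH quench at −78 °C
Reagents that add atoms: none
Why: Dianion alkylation of a hydroxy lactone, in which the lactone enolate of 14 is C-methylated on the face opposite the bulky C5 substituent to give the 3,5-trans lactone (C7 R) while the lithium alkoxide is not methylated at −78 °C.

Step 8
Reactants: 15 (3R,5S)-5-{[(4R,5R)-5-(hydroxymethyl)-2,2,4-trimethyl-1,3-dioxolan-4-yl]methyl}-3-methyloxolan-2-one; 16 umbelliferone (7-hydroxy-2H-chromen-2-one)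
Product: 17 7-{[(4R,5R)-2,2,5-trimethyl-5-{[(2S,4R)-4-methyl-5-oxooxolan-2-yl]methyl}-1,3-dioxolan-4-yl]methoxy}-2H-chromen-2-one
Conditions: PPh3, DIAD, THF, 0 °C → rt
Reagents that add atoms: none
Why: Mitsunobu etherification, an SN2 displacement at the activated primary CH2 by the acidic 7-hydroxycoumarin, in which no stereocentre takes part and the dioxolane keeps the C2/C3 oxygens out of the reaction.

Step 9
Reactants: 17 7-{[(4R,5R)-2,2,5-trimethyl-5-{[(2S,4R)-4-methyl-5-oxooxolan-2-yl]methyl}-1,3-dioxolan-4-yl]methoxy}-2H-chromen-2-one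
Product: 18 7-{[(2R,3R)-2,3-dihydroxy-3-methyl-4-[(2S,4R)-4-methyl-5-oxooxolan-2-yl]butyl]oxy}-2H-chromen-2-one (CNP0331202.1)
Conditions: AcOH/H2O (4:1), 45 °C
Reagents that add atoms: none
Why: Acid-catalysed hydrolysis of the isopropylidene ketal cleaves only acetal C–O bonds, so the four stereocentres are retained and both the γ-lactone and the coumarin survive the mild aqueous acid.

**Compound list**

1 | 4,6-dimethyl-2H-pyran-2-one | O=c1cc(C)cc(C)o1 | starting material
2 | tert-butyl bromoacetate | CC(C)(C)OC(=O)CBr | starting material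
3 | lithium trienolate of 1 (lithium 4-methyl-6-methylidene-6H-pyran-2-olate) | C=C1C=C(C)C=C(O[Li])O1 | intermediate (not isolated)
4 | tert-butyl 3-(4-methyl-2-oxo-2H-pyran-6-yl)propanoate | O=c1cc(C)cc(CCC(=O)OC(C)(C)C)o1 | intermediate
5 | tert-butyl 3-[(2S)-4-methyl-6-oxo-3,6-dihydro-2H-pyran-2-yl]propanoate | O=C1C=C(C)C[C@H](CCC(=O)OC(C)(C)C)O1 | intermediate
6 | potassium (2S,4S)-2-[3-(tert-butoxy)-3-oxopropyl]-4-(tert-butylperoxy)-4-methyl-3,4-dihydro-2H-pyran-6-olate (peroxy group trans to the side chain) | [K+].[O-]C1=C[C@@](C)(OOC(C)(C)C)C[C@H](CCC(=O)OC(C)(C)C)O1 | intermediate (not isolated)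
7 | tert-butyl 3-[(1S,4S,6S)-6-methyl-2-oxo-3,7-dioxabicyclo[4.1.0]heptan-4-yl]propanoate (oxirane trans to the side chain) | O=C1O[C@@H](CCC(=O)OC(C)(C)C)C[C@]2(C)O[C@H]12 | intermediate
8 | tert-butyl 3-[(2S,4R,5S)-4,5-dihydroxy-4-methyl-6-oxooxan-2-yl]propanoate | O=C1O[C@@H](CCC(=O)OC(C)(C)C)C[C@@](C)(O)[C@@H]1O | intermediate (not isolated)
9 | 3-[(2S,4R,5S)-4,5-dihydroxy-4-methyl-6-oxooxan-2-yl]propanoic acid | O=C1O[C@@H](CCC(=O)O)C[C@@](C)(O)[C@@H]1O | intermediate (not isolated)
10 | (2S,3R)-2,3-dihydroxy-3-methyl-4-[(2S)-5-oxooxolan-2-yl]butanoic acid | OC(=O)[C@@H](O)[C@](C)(O)C[C@@H]1CCC(=O)O1 | intermediate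
11 | methyl (4S,5R)-2,2,5-trimethyl-5-{[(2S)-5-oxooxolan-2-yl]methyl}-1,3-dioxolane-4-carboxylate | COC(=O)[C@H]1OC(C)(C)O[C@]1(C)C[C@@H]2CCC(=O)O2 | intermediate
12 | (5S)-5-{[(4R,5R)-5-(hydroxymethyl)-2,2,4-trimethyl-1,3-dioxolan-4-yl]methyl}oxolan-2-one | OC[C@H]1OC(C)(C)O[C@]1(C)C[C@@H]2CCC(=O)O2 | intermediate
13 | iodomethane | CI | starting material
14 | dilithium alkoxide/lactone enolate of 12 | [Li]OC[C@H]1OC(C)(C)O[C@]1(C)C[C@@H]2CC=C(O[Li])O2 | intermediate (not isolated)
15 | (3R,5S)-5-{[(4R,5R)-5-(hydroxymethyl)-2,2,4-trimethyl-1,3-dioxolan-4-yl]methyl}-3-methyloxolan-2-one | OC[C@H]1OC(C)(C)O[C@]1(C)C[C@@H]2C[C@@H](C)C(=O)O2 | intermediate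
16 | umbelliferone (7-hydroxy-2H-chromen-2-one) | O=c1ccc2ccc(O)cc2o1 | starting material
17 | 7-{[(4R,5R)-2,2,5-trimethyl-5-{[(2S,4R)-4-methyl-5-oxooxolan-2-yl]methyl}-1,3-dioxolan-4-yl]methoxy}-2H-chromen-2-one | O=c1ccc2ccc(OC[C@H]3OC(C)(C)O[C@]3(C)C[C@@H]4C[C@@H](C)C(=O)O4)cc2o1 | intermediate
18 | 7-{[(2R,3R)-2,3-dihydroxy-3-methyl-4-[(2S,4R)-4-methyl-5-oxooxolan-2-yl]butyl]oxy}-2H-chromen-2-one | C[C@@H]1C[C@@H](C[C@@](C)(O)[C@H](O)COc2ccc3ccc(=O)oc3c2)OC1=O | target

**Summary**

Total step count: 9. Longest linear sequence: 9 steps (1 → 18).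

Steps most likely to fail:

Step 3 (key step). Conjugate addition of the peroxide anion to the methyl-substituted β-carbon may be slow. Acyl attack on the lactone, γ-deprotonation with ring opening to the dienoic acid, or attack on the wrong face could then compete. Fallback: setting out from 5, the oxygen is delivered electrophilically by methyl(trifluoromethyl)dioxirane generated in situ (Oxone, 1,1,1-trifluoroacetone, NaHCO3, MeCN/aqueous Na2EDTA, 0 °C). This is a concerted, base-free oxygen transfer to the trisubstituted alkene, which should again come from the face away from the C5 side chain. It returns to the route directly at 7, and no new compound arises (F0).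

Step 4. In the protic medium the protonated oxirane may ionise at C3 before water arrives. That would erode the inversion (C3 epimer) or open elimination and 1,2-shift pathways. Fallback: setting out from 7, the oxirane is converted into the ketal by acetone with catalytic BF3·OEt2 at −30 °C. The acetone oxygen attacks C3 anti to the complexed oxirane oxygen, which then closes on the oxocarbenium carbon, in a non-ionising medium at low temperature. This should give the trans-fused isopropylidene lactone tert-butyl 3-[(2S,4R,5S)-4,5-(isopropylidenedioxy)-4-methyl-6-oxooxan-2-yl]propanoate F1. Aqueous TFA then hydrolyses the ketal and the tert-butyl ester and allows the lactone exchange, cleaving only acetal and acyl C–O bonds, and the route is rejoined at 10.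

Step 6. Hydride attack or alcoholysis at the γ-lactone may compete with reduction of the ester, so that chemoselectivity is lost. Fallback: setting out from 11, LiOH in THF/H2O at 0 °C saponifies the methyl ester and opens the lactone to the dilithium hydroxy dicarboxylate dilithium (4S,5R)-5-[(2S)-4-carboxylato-2-hydroxybutyl]-2,2,5-trimethyl-1,3-dioxolane-4-carboxylate F2. Brief cold acidification (1 M HCl to pH 3) recloses the γ-lactone and gives the acid (4S,5R)-2,2,5-trimethyl-5-{[(2S)-5-oxooxolan-2-yl]methyl}-1,3-dioxolane-4-carboxylic acid F3. BH3·SMe2 in THF at 0 °C reduces the carboxylic acid selectively over the lactone, and the route is rejoined at 12.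

**Further compounds**

F0 | step 3 | none | none
F1 | step 4 | tert-butyl 3-[(2S,4R,5S)-4,5-(isopropylidenedioxy)-4-methyl-6-oxooxan-2-yl]propanoate (trans-fused acetonide of 8) | O=C1O[C@@H](CCC(=O)OC(C)(C)C)C[C@@]2(C)OC(C)(C)O[C@H]12
F2 | step 6 | dilithium (4S,5R)-5-[(2S)-4-carboxylato-2-hydroxybutyl]-2,2,5-trimethyl-1,3-dioxolane-4-carboxylate | [Li+].[Li+].[O-]C(=O)[C@H]1OC(C)(C)O[C@]1(C)C[C@@H](O)CCC([O-])=O
F3 | step 6 | (4S,5R)-2,2,5-trimethyl-5-{[(2S)-5-oxooxolan-2-yl]methyl}-1,3-dioxolane-4-carboxylic acid | OC(=O)[C@H]1OC(C)(C)O[C@]1(C)C[C@@H]2CCC(=O)O2
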